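## Structural features

The target is a biflavonoid of the profisetinidin type. An upper flavan-3-ol (ring A benzo, ring C pyran, ring B catechol; atoms unprimed) is bonded through C4 to C6' of a lower flavan-3,4-diol (ring D benzo, ring F pyran, ring E catechol; atoms primed). Each pyran carries three contiguous stereocentres: C2 (R), C3 (S), C4 (S) above and C2' (R), C3' (S), C4' (S) below. Both triads are 2,3-trans-3,4-cis, so ring D is cis to the C3 hydroxyl and the C4' hydroxyl is cis to the C3' hydroxyl. C4 is a diarylmethine whose two aryl groups are both 2,4-dioxygenated benzene rings. Ring A has its ortho oxygen in ring C and its para oxygen free; ring D has its ortho oxygen (C7') free and its para oxygen (C8a') in ring F. The configuration at C4 therefore rests on telling two nearly identical resorcinol rings apart. The fragile groups are the benzylic C4' hydroxyl para to the C7' oxygen (ionisation under acid, hydrogenolysis), the catechols and phenols (oxidation), the doubly benzylic C4–H and the benzylic C2–O1 and C2'–O1' bonds. The real difficulty is the C4–C6' bond: arylation of a flavan C4 cation by a resorcinol prefers the 3,4-trans isomer and can also attack C8', whereas the target needs 3,4-cis and C6' only. The key step uses the pattern of ring D (carbon at C6' and C4a', oxygen at C7' and C8a', hydrogen at C5' and C8'), which is what the union of a vinylketene (C8a', C6', C5', C4a') with a silyloxyalkyne (C8', C7') gives. Ring D can therefore be grown on a C4 stereocentre that is already in place, with its two oxygens differentiated from the start (C7' silyl ether, C8a' free phenol).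

## Logic of the disconnections

**37 ⇒ 36 ⇒ 35.** Five O–benzyl bonds (36) and the C7'–O–Si bond (35) are added back. Every phenol must be masked while oxidants, bases and π-acids are used, and only groups that leave under neutral conditions are tolerable next to the C4' hydroxyl. The skeleton is unchanged, but all earlier chemistry becomes that of lipophilic, non-oxidisable ethers. The forward steps must be buffered (desilylation) and must stop before the benzylic C4'–O bond is touched (hydrogenolysis).

**35 ⇒ 34.** The C3'–O and C4'–O bonds are cut. A cis-diol on a ring is the signature of a syn-dihydroxylation, and two stereocentres disappear, leaving a flav-3-ene. The forward step must add to the face opposite ring E, and no other alkene may be present, which is why ring C must be closed before ring F.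

**34 ⇒ 33.** The C4'–C4a' bond is cut. The flav-3-ene is the hydroarylation product of an aryl propargyl ether, so ring F opens to a side chain on the C8a' oxygen. The forward step must attack C4a' and not C8', and must leave C2' untouched.

**33 ⇒ 32 ⇒ 31 ⇒ 30.** The O1–C2 bond is cut (phenol onto a benzylic epoxide carbon), then the two epoxide C–O bonds. Ring C and the stereocentres C2 and C3 reduce to one E double bond. The forward steps need a reagent-controlled epoxidation next to the existing C4 centre and a 6-endo opening with inversion at C2. Only the ring A ortho oxygen may be free at that moment. This is why that oxygen carries an allyl ether (cleaved by zerovalent palladium under neutral conditions) and not an acetal. An acetal would need acid next to the electron-rich styrene, and would force the epoxidation to be run on free phenols. The C7' oxygen stays silylated.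

**30 ⇒ 26 + 29 (29 ⇒ 28 ⇒ 27).** The C8a'O–C2' bond is cut. The whole ring E / C2' / C3' / C4' unit arrives as a racemic propargylic ester made in two steps from an aldehyde. The forward step must set C2' by catalyst control and alkylate oxygen, not carbon.

**26 ⇒ 16 + 21.** The key disconnection removes ring D: C6'–C7', C8'–C8a' and C4a'–C8a' are cut. The C5'–C6' bond is also new in the forward sense, because in 16 the vinyl group sits on the carbonyl carbon and is moved to C6' by the Wolff shift. The aromatic ring is traded for a diazo enone and a two-carbon ynol ether; the regiochemical problem (C6' against C8') and the differentiation of the two ring D oxygens vanish. The forward step must favour the Wolff shift over other carbene pathways and must not touch the styrene or C4.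

**16 ⇒ 15 ⇒ 14.** The C=N2 bond is replaced by C–H, which leaves an α,β-unsaturated ketone with one enolisable position. The forward step needs regioselective enolisation without Michael chemistry at the vinyl ketone.

**14 ⇒ 13 ⇒ 12 ⇒ 11.** The carbonyl–vinyl bond is cut, leaving a carboxylic acid as the acyl donor. The forward step must stop at mono-addition and keep the liberated amine off the enone.

**11 ⇒ 10 ⇒ 9 ⇒ 8.** The C4–CH2 bond is cut as a [3,3] shift. The C4 stereocentre, which is hard to make directly, is traded for a carbinol stereocentre two atoms away, and the E styrene appears at the same time. The forward step needs a chair transition state with full chirality transfer under conditions that do not ionise the diaryl allylic ester.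

**8 ⇒ 7 ⇒ 6.** The acetate C–O bond, then the carbinol C–H bond, are cut. The only stereocentre left is removed, giving an achiral enone. The forward step is an enantioselective 1,2-reduction of an aryl alkenyl ketone.

**6 ⇒ 3 + 5 (3 ⇒ 2 ⇒ 1; 5 ⇒ 4).** The Cα=Cβ bond is cut as an aldol condensation. Ring A arrives as an aldehyde and ring B as a methyl ketone, so that the carbinol lies next to ring B and the [3,3] shift delivers carbon to the ring A side. The only demands are a regioselective first O-alkylation of 1 and base-stable ethers.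

**21 ⇒ 20 ⇒ 19 ⇒ 17 + 18.** The O–Si and C–O bonds of the ynol ether are cut back to an acetylide, an electrophilic oxygen source and a silyl triflate. The forward step must silylate oxygen, not carbon; the bulky silyl group ensures this.

## Other disconnections considered

**Alternative 1:** The cut is at C2–ring B and C2'–ring E. Forward, a bis(2-ethoxy-2H-chromene) A1 would be ionised twice by Yb(OTf)3 with a tartaric acid-derived diol, and diethyl [3,4-bis(benzyloxy)phenyl]boronate A2 would add to both benzopyrylium ions to give the bis(flav-3-ene) A3.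
- In its favour: it is the most convergent plan. Both catechol rings and both C2 centres come from one reagent and one catalyst, rings C and F exist beforehand, and A1 is reachable by a biaryl-type coupling. On step count it is better than the chosen plan.
- Against it here: A3 has an sp2 C4, so the hardest stereocentre is still to be made. Hydroboration–oxidation anti to ring B would give 2,3-trans but adds H and OH syn, which places ring D trans to the C3 hydroxyl, the C4 epimer of the target. The 3,4-cis isomer would need a longer detour. The two alkenes of A3 (one to be hydrated, one to be dihydroxylated) would have to be distinguished. Two ionisations in one molecule, one of them giving a well-stabilised 4-aryl cation, may not both proceed with full catalyst control.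
- Comparison: Alternative 1 is better on convergence and the equal of the chosen plan for C2 and C2'. The chosen plan is better for C4, which it sets first by a sigmatropic shift with a predictable outcome.

**Alternative 2:** The cut is at C4'–C4a'. Forward, (Ph3P)AuNTf2 would activate the alkyne of the (S)-propargyl ether A4 and the ring D carbon para to the C7' oxygen would close ring F to give the flav-3-ene A5.
- In its favour: it is mild, catalytic and atom-economic. C2' is made beforehand in an acyclic ether, and the product is ready for the cis-dihydroxylation. The chosen plan uses the same transformation as step 18, so on ring F the two are equal.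
- Against it as the strategic centre: it leaves the real problem unsolved. A4 already contains the C4–C6' bond with the 3,4-cis configuration. The usual route to such 4-aryl-flavan-3-ols, capture of a C4 cation by a resorcinol, favours 3,4-trans and has to control C6' against C8'.
- Comparison: Alternative 2 is a component of the chosen plan rather than a rival; the benzannulation supplies what it lacks.

**Alternative 3:** The cut is at C3–C4. Forward, SmI2 would reduce the diaryl ketone of the keto aldehyde A6 to a ketyl, which would add to the tethered aldehyde. Chelation of both oxygens to trivalent samarium would give the 3,4-cis-diol A7 with ring B equatorial (2,3-trans).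
- In its favour: ring D arrives as a ready-made resorcinol unit and the diaryl ketone is easy to make. Ring C, C3 and C4 form in one step. For the upper half it is shorter than the chosen plan and equal in the control of C2 against C3.
- Against it here: A6 is an α-aryl-α-aryloxy aldehyde, whose stereocentre is prone to enolisation. A7 carries a tertiary benzylic hydroxyl at C4 that must be replaced by hydrogen from one defined face through a diarylmethyl cation, under acid that also threatens the C2–O1 bond. The stabilised diaryl ketyl may add slowly. Ring F would still have to be built as in the chosen plan.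
- Comparison: Alternative 3 is better on convergence. The chosen plan is better on the security of C2 and C4, because neither centre passes through an enolisable or cationic stage.

Key step: step 12

Assumption: in step 5 the aryl group on the carbonyl is taken to act as the large substituent, so that the (R)-oxazaborolidine gives the S alcohol; if the sense proves opposite, the antipodal catalyst is used.

Assumption: in step 15 the pybox antipode is the one that a model run on a simple phenol shows to give the S ether; the (R,R) ligand is written.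

## Route

Step 1
Reactants: 1 2,4-dihydroxybenzaldehyde
Product: 2 4-(benzyloxy)-2-hydroxybenzaldehyde
Conditions: BnBr (1.05 equiv), NaHCO3, KI (cat.), MeCN, 80 °C
Reagents that add atoms: benzyl bromide, BrCc1ccccc1
Why: Williamson etherification; the 2-hydroxyl is held in a hydrogen bond to the formyl group and is less nucleophilic, so the 4-hydroxyl should be alkylated selectively under a weak base.

Step 2
Reactants: 2 4-(benzyloxy)-2-hydroxybenzaldehyde
Product: 3 2-(allyloxy)-4-(benzyloxy)benzaldehyde
Conditions: allyl bromide, K2CO3, DMF, 20 °C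
Reagents that add atoms: allyl bromide, C=CCBr
Why: Williamson etherification of the remaining phenol; the allyl ether is stable to every base and nucleophile used before the key step and is later the only group removable by zerovalent palladium.

Step 3
Reactants: 4 3',4'-dihydroxyacetophenone
Product: 5 3',4'-bis(benzyloxy)acetophenone
Conditions: BnBr (2.2 equiv), K2CO3, DMF, 60 °C
Reagents that add atoms: benzyl bromide, BrCc1ccccc1
Why: Twofold Williamson etherification of the catechol, which would otherwise be oxidised or deprotonated in later steps.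

Step 4
Reactants: 3 2-(allyloxy)-4-(benzyloxy)benzaldehyde; 5 3',4'-bis(benzyloxy)acetophenone
Product: 6 (E)-3-[2-(allyloxy)-4-(benzyloxy)phenyl]-1-[3,4-bis(benzyloxy)phenyl]prop-2-en-1-one
Conditions: KOH (aq.), EtOH–THF, 20 °C
Reagents that add atoms: none
Why: Claisen–Schmidt condensation; the aldehyde has no α-hydrogen and the aldol dehydrates to the conjugated E enone, which places the carbonyl next to ring B as the later [3,3] shift requires.

Step 5
Reactants: 6 (E)-3-[2-(allyloxy)-4-(benzyloxy)phenyl]-1-[3,4-bis(benzyloxy)phenyl]prop-2-en-1-one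
Product: 7 (S,E)-3-[2-(allyloxy)-4-(benzyloxy)phenyl]-1-[3,4-bis(benzyloxy)phenyl]prop-2-en-1-ol
Conditions: (R)-1-methyl-3,3-diphenyltetrahydro-1H,3H-pyrrolo[1,2-c][1,3,2]oxazaborole (15 mol%), catecholborane, toluene, −78 °C; aq. NaOH work-up
Reagents that add atoms: none
Why: CBS reduction; the ketone binds to the catalyst boron anti to the aryl group and hydride is delivered to one face, which should give the S carbinol by 1,2-reduction. Catecholborane at −78 °C does not hydroborate the allyl ether, and the basic work-up protects the ionisable diaryl allylic alcohol.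

Step 6
Reactants: 7 (S,E)-3-[2-(allyloxy)-4-(benzyloxy)phenyl]-1-[3,4-bis(benzyloxy)phenyl]prop-2-en-1-ol
Product: 8 (S,E)-3-[2-(allyloxy)-4-(benzyloxy)phenyl]-1-[3,4-bis(benzyloxy)phenyl]prop-2-en-1-yl acetate
Conditions: Ac2O, Et3N, 4-(dimethylamino)pyridine (cat.), CH2Cl2, 0 °C; filtration through Et3N-deactivated silica
Reagents that add atoms: acetic anhydride, CC(=O)OC(C)=O
Why: Base-mediated O-acylation leaves the C–O bond untouched, so the configuration is kept; acid is excluded because the ester can ionise to a diaryl allyl cation, and the product is used at once.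

Step 7
Reactants: 8 (S,E)-3-[2-(allyloxy)-4-(benzyloxy)phenyl]-1-[3,4-bis(benzyloxy)phenyl]prop-2-en-1-yl acetate
Product: 11 (R,E)-3-[2-(allyloxy)-4-(benzyloxy)phenyl]-5-[3,4-bis(benzyloxy)phenyl]pent-4-enoic acid, via silyl ketene acetal 9 (not isolated), via trimethylsilyl ester 10 (not isolated)
Conditions: LDA, Me3SiCl, THF, −78 °C to 20 °C; aq. NH4Cl
Reagents that add atoms: none
Why: Ireland–Claisen rearrangement; in the chair transition state ring B sits equatorial on the carbinol carbon, so the new C–C bond forms suprafacially on one face of the styrene. This should transfer the S carbinol configuration to R at the ring A-bearing carbon (C4 of the target) and give the E styrene. The shift runs at or below room temperature in a non-ionising medium.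

Step 8
Reactants: 11 (R,E)-3-[2-(allyloxy)-4-(benzyloxy)phenyl]-5-[3,4-bis(benzyloxy)phenyl]pent-4-enoic acid
Product: 13 (R,E)-3-[2-(allyloxy)-4-(benzyloxy)phenyl]-5-[3,4-bis(benzyloxy)phenyl]-N-methoxy-N-methylpent-4-enamide, via acyl imidazolide 12 (not isolated)
Conditions: 1,1'-carbonyldiimidazole, CH2Cl2, 20 °C; then MeNH(OMe)·HCl
Reagents that add atoms: N,O-dimethylhydroxylamine hydrochloride, CNOC.Cl
Why: Amide formation through the acyl imidazole under neutral conditions; the stereocentre is β to the carbonyl and cannot epimerise.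

Step 9
Reactants: 13 (R,E)-3-[2-(allyloxy)-4-(benzyloxy)phenyl]-5-[3,4-bis(benzyloxy)phenyl]-N-methoxy-N-methylpent-4-enamide
Product: 14 (R,E)-5-[2-(allyloxy)-4-(benzyloxy)phenyl]-7-[3,4-bis(benzyloxy)phenyl]hepta-1,6-dien-3-one
Conditions: CH2=CHMgBr, THF, −78 °C to 0 °C; inverse quench into cold 1 M HCl
Reagents that add atoms: vinylmagnesium bromide, C=C[Mg]Br
Why: Weinreb ketone synthesis; the chelated tetrahedral adduct prevents a second addition, and the cold acidic inverse quench protonates the liberated amine before it can add to the enone. The vinyl ketone is taken on without storage.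

Step 10
Reactants: 14 (R,E)-5-[2-(allyloxy)-4-(benzyloxy)phenyl]-7-[3,4-bis(benzyloxy)phenyl]hepta-1,6-dien-3-one
Product: 16 (R,E)-5-[2-(allyloxy)-4-(benzyloxy)phenyl]-7-[3,4-bis(benzyloxy)phenyl]-4-diazohepta-1,6-dien-3-one, via trifluoroacetyl diketone 15 (not isolated)
Conditions: LiHMDS, THF, −78 °C (ketone added slowly); CF3CO2CH2CF3; then MeSO2N3, Et3N, H2O (1 equiv), MeCN, 20 °C
Reagents that add atoms: methanesulfonyl azide, CS(=O)(=O)N=[N+]=[N-]
Why: Detrifluoroacetylative diazo transfer, the standard route to α'-diazo enones; the ketone has only one enolisable position, the trifluoroacetyl group activates it for transfer and is then lost by retro-Claisen cleavage. C4–H is not acidic enough to be touched by the amide base at −78 °C.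

Step 11
Reactants: 17 acetylene; 18 triisopropylsilyl trifluoromethanesulfonate
Product: 21 (triisopropylsilyloxy)acetylene, via lithium acetylide 19 (not isolated), via lithium ethynolate 20 (not isolated)
Conditions: n-BuLi, THF, −78 °C; t-BuOOLi (from t-BuOOH and LiHMDS), −78 °C to −20 °C; then 18, −78 °C to 0 °C
Reagents that add atoms: tert-butyl hydroperoxide, CC(C)(C)OO
Why: Oxidation of a lithium acetylide by the electrophilic oxygen of lithium tert-butyl peroxide gives the ynolate, the general route to siloxyalkynes from terminal alkynes; the bulky silyl triflate silylates oxygen rather than carbon. The low temperature holds the monolithium acetylide against disproportionation.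

Step 12
Reactants: 16 (R,E)-5-[2-(allyloxy)-4-(benzyloxy)phenyl]-7-[3,4-bis(benzyloxy)phenyl]-4-diazohepta-1,6-dien-3-one; 21 (triisopropylsilyloxy)acetylene
Product: 26 4-{(1R,2E)-1-[2-(allyloxy)-4-(benzyloxy)phenyl]-3-[3,4-bis(benzyloxy)phenyl]prop-2-en-1-yl}-3-[(triisopropylsilyl)oxy]phenol, via vinylketene 22 (not isolated), via vinylcyclobutenone 23 (not isolated), via dienylketene 24 (not isolated), via cyclohexadienone 25 (not isolated)
Conditions: 21 (3 equiv), hν (365 nm LED, Pyrex), ClCH2CH2Cl, 20 °C; then 80 °C
Reagents that add atoms: none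
Why: Light of 365 nm excites only the diazo ketone chromophore of 16, so the styrene should neither isomerise nor enter di-π-methane pathways; loss of N2 with a 1,2-shift of the vinyl group (Wolff rearrangement) gives vinylketene 22, in which C5' is now bonded to C6'. The nucleophilic unsubstituted carbon of 21 adds to the ketene carbonyl carbon and the four-membered ring closes at the ketene α-carbon ([2+2] cycloaddition) to give 23; strain release drives its 4π-electrocyclic opening to 24, which closes ring D by a thermal disrotatory 6π-electrocyclisation (C4a' onto C8a') to 25 and tautomerises to phenol 26. The closest known reaction type is the Danheiser benzannulation in its photochemical Wolff variant, which converts α-diazo enones and siloxyalkynes into resorcinol mono-silyl ethers. Four ring bonds are new: C5'–C6' from the Wolff shift, and C6'–C7', C8'–C8a' and C4a'–C8a' from the cycloaddition–electrocyclisation cascade. No stereocentre is made; C4 is attached to the reacting π systems but is never α to a carbonyl in 22–25, so it should be carried through unchanged. The regiochemistry (silyloxy at C7' ortho to C4, hydroxyl at C8a' para to it, hydrogen at C8') follows from the polarity of the ynol ether and is secured by using the terminal alkyne. The selectivity at risk is the Wolff shift against a 1,2-hydride shift from C4; the safeguards are rearrangement from the s-cis diazo ketone at room temperature and an excess of 21, which also keeps 22 from dimerising or acylating 26.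

Step 13
Reactants: 27 3,4-bis(benzyloxy)benzaldehyde
Product: 28 rac-1-[3,4-bis(benzyloxy)phenyl]prop-2-yn-1-ol
Conditions: HC≡CMgBr, THF, 0 °C; aq. NH4Cl
Reagents that add atoms: ethynylmagnesium bromide, C#C[Mg]Br
Why: Grignard addition to an aldehyde; no stereocontrol is needed because step 15 is stereoconvergent.

Step 14
Reactants: 28 rac-1-[3,4-bis(benzyloxy)phenyl]prop-2-yn-1-ol
Product: 29 rac-1-[3,4-bis(benzyloxy)phenyl]prop-2-yn-1-yl acetate
Conditions: Ac2O, Et3N, 4-(dimethylamino)pyridine (cat.), CH2Cl2, 0 °C
Reagents that add atoms: acetic anhydride, CC(=O)OC(C)=O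
Why: O-acylation supplies the leaving group for the copper-catalysed substitution; acid is excluded because the ester is an electron-rich benzylic propargylic one.

Step 15
Reactants: 26 4-{(1R,2E)-1-[2-(allyloxy)-4-(benzyloxy)phenyl]-3-[3,4-bis(benzyloxy)phenyl]prop-2-en-1-yl}-3-[(triisopropylsilyl)oxy]phenol; 29 rac-1-[3,4-bis(benzyloxy)phenyl]prop-2-yn-1-yl acetate
Product: 30 the ether of 26 in which the phenolic oxygen carries the (S)-1-[3,4-bis(benzyloxy)phenyl]prop-2-yn-1-yl group
Conditions: (CuOTf)2·C6H6 (2.5 mol%), 2,6-bis[(4R)-4-phenyl-4,5-dihydrooxazol-2-yl]pyridine (6 mol%), i-Pr2NEt, MeOH, −20 °C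
Reagents that add atoms: none
Why: Copper-catalysed enantioselective propargylic etherification of phenols; the copper acetylide of the ester ionises to a copper-bound allenylidene and the phenoxide adds at the propargylic carbon inside the chiral pocket. Both enantiomers of 29 converge on the S ether (C2' of the target); the only free hydroxyl in 26 is the C8a' phenol, and the distant C4 centre should not interfere.

Step 16
Reactants: 30 the (S)-propargyl ether of 26
Product: 31 the trans-epoxide of the styryl double bond of 30, S at both oxirane carbons (C2 and C3 of the target)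
Conditions: 1,2:4,5-di-O-isopropylidene-β-L-erythro-2,3-hexodiulo-2,6-pyranose (0.5 equiv), Oxone, K2CO3, Bu4NHSO4 (cat.), MeCN–CH2(OMe)2/aq. Na2B4O7–Na2EDTA, 0 °C
Reagents that add atoms: potassium peroxymonosulfate, [K+].[O-]S(=O)(=O)OO
Why: Shi epoxidation; the chiral dioxirane attacks trans-disubstituted aryl alkenes through a spiro transition state, and the ketone from L-fructose gives the (S,S)-epoxide (the D-series gives R,R). Every phenol is etherified, the terminal alkyne and the allyl ether react far more slowly than the electron-rich trans-styrene, and the basic medium preserves the acid-labile epoxide, which is used crude.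

Step 17
Reactants: 31 the (2S,3S)-epoxide
Product: 33 (2R,3S,4R)-7-(benzyloxy)-2-[3,4-bis(benzyloxy)phenyl]-4-[4-{[(1S)-1-[3,4-bis(benzyloxy)phenyl]prop-2-yn-1-yl]oxy}-2-[(triisopropylsilyl)oxy]phenyl]chroman-3-ol, via epoxy phenol 32 (not isolated)
Conditions: Pd(PPh3)4 (5 mol%), morpholine, THF, 0 °C to 20 °C; filtration; pyridinium p-toluenesulfonate (cat.), CH2Cl2, 0 °C
Reagents that add atoms: none
Why: Zerovalent palladium ionises the aryl allyl ether and morpholine traps the allyl group (Tsuji–Trost deallylation); neither the silyl ether, the benzyl ethers nor the propargyl ether should respond under these conditions. The freed ring A phenol opens the epoxide at the benzylic carbon C2 (6-endo, favoured by the electron-rich ring B and by crowding at C3) with inversion, giving C2 (R) and leaving C3 (S): the 2,3-trans-3,4-cis flavan-3-ol. C4 is R in 33 only because the silyloxy group raises the CIP rank of ring D; the geometry is that of the target.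

Step 18
Reactants: 33 the 2,3-trans-3,4-cis flavan-3-ol carrying the propargyl ether
Product: 34 (2R,3S,4R)-7-(benzyloxy)-2-[3,4-bis(benzyloxy)phenyl]-4-{(2S)-2-[3,4-bis(benzyloxy)phenyl]-7-[(triisopropylsilyl)oxy]-2H-chromen-6-yl}chroman-3-ol
Conditions: (Ph3P)AuNTf2 (3 mol%), CH2Cl2, 20 °C
Reagents that add atoms: none
Why: Gold-catalysed 6-endo-dig hydroarylation of an aryl propargyl ether; the arene attacks the gold-bound alkyne and protodeauration gives the 2H-chromene. C4a' is para to the silyloxy group and unhindered, whereas C8' lies between two oxygens and under the triisopropylsilyl group; C2' is not involved and the C3 hydroxyl cannot reach the alkyne.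

Step 19
Reactants: 34 the flav-3-ene
Product: 35 (2R,3S,4S)-2-[3,4-bis(benzyloxy)phenyl]-6-{(2R,3S,4R)-7-(benzyloxy)-2-[3,4-bis(benzyloxy)phenyl]-3-hydroxychroman-4-yl}-7-[(triisopropylsilyl)oxy]chroman-3,4-diol
Conditions: OsO4 (2 mol%), N-methylmorpholine N-oxide, acetone–H2O, 0 °C to 20 °C; aq. Na2SO3
Reagents that add atoms: N-methylmorpholine N-oxide, C[N+]1([O-])CCOCC1; water, O
Why: Upjohn dihydroxylation; syn addition to the only alkene, on the face opposite the C2' aryl group, should give the 2,3-trans-3,4-cis diol (C3' S, C4' S). The medium is neutral, so the benzylic C4' hydroxyl does not ionise.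

Step 20
Reactants: 35 the silyl-protected flavan-3,4-diol
Product: 36 (2R,3S,4S)-2-[3,4-bis(benzyloxy)phenyl]-6-{(2R,3S,4S)-7-(benzyloxy)-2-[3,4-bis(benzyloxy)phenyl]-3-hydroxychroman-4-yl}chroman-3,4,7-triol
Conditions: Bu4NF, AcOH (1:1), THF, 0 °C
Reagents that add atoms: none
Why: Fluoride cleaves the aryl O–Si bond; the acetic acid buffer keeps the C7' phenol protonated, so it cannot expel the para-benzylic C4' hydroxyl as a quinone methide.

Step 21
Reactants: 36 the penta-O-benzyl ether
Product: 37 (2R,3S,4S)-2-(3,4-dihydroxyphenyl)-6-[(2R,3S,4S)-2-(3,4-dihydroxyphenyl)-3,7-dihydroxychroman-4-yl]chroman-3,4,7-triol (CNP0280090.1)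
Conditions: H2 (1 atm), Pd(OH)2/C, THF–MeOH, 20 °C; filtration under argon
Reagents that add atoms: none
Why: Hydrogenolysis of aryl benzyl ethers is fast in neutral solvent, whereas cleavage of a secondary benzylic alcohol normally needs acid; the reaction is stopped when the last benzyl group has gone. No stereocentre is touched.

## Compound list

1 | 2,4-dihydroxybenzaldehyde | O=Cc1ccc(O)cc1O | starting material
2 | 4-(benzyloxy)-2-hydroxybenzaldehyde | O=Cc1ccc(OCc2ccccc2)cc1O | intermediate
3 | 2-(allyloxy)-4-(benzyloxy)benzaldehyde | O=Cc1ccc(OCc2ccccc2)cc1OCC=C | intermediate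
4 | 3',4'-dihydroxyacetophenone | CC(=O)c1ccc(O)c(O)c1 | starting material
5 | 3',4'-bis(benzyloxy)acetophenone | CC(=O)c1ccc(OCc2ccccc2)c(OCc2ccccc2)c1 | intermediate
6 | (E)-3-[2-(allyloxy)-4-(benzyloxy)phenyl]-1-[3,4-bis(benzyloxy)phenyl]prop-2-en-1-one | O=C(/C=C/c1ccc(OCc2ccccc2)cc1OCC=C)c1ccc(OCc2ccccc2)c(OCc2ccccc2)c1 | intermediate
7 | (S,E)-3-[2-(allyloxy)-4-(benzyloxy)phenyl]-1-[3,4-bis(benzyloxy)phenyl]prop-2-en-1-ol | O[C@@H](/C=C/c1ccc(OCc2ccccc2)cc1OCC=C)c1ccc(OCc2ccccc2)c(OCc2ccccc2)c1 | intermediate
8 | (S,E)-3-[2-(allyloxy)-4-(benzyloxy)phenyl]-1-[3,4-bis(benzyloxy)phenyl]prop-2-en-1-yl acetate | CC(=O)O[C@@H](/C=C/c1ccc(OCc2ccccc2)cc1OCC=C)c1ccc(OCc2ccccc2)c(OCc2ccccc2)c1 | intermediate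
9 | O-trimethylsilyl ketene acetal of 8 | C=C(O[Si](C)(C)C)O[C@@H](/C=C/c1ccc(OCc2ccccc2)cc1OCC=C)c1ccc(OCc2ccccc2)c(OCc2ccccc2)c1 | intermediate (not isolated)
10 | trimethylsilyl ester of 11 | C[Si](C)(C)OC(=O)C[C@@H](c1ccc(OCc2ccccc2)cc1OCC=C)/C=C/c1ccc(OCc2ccccc2)c(OCc2ccccc2)c1 | intermediate (not isolated)
11 | (R,E)-3-[2-(allyloxy)-4-(benzyloxy)phenyl]-5-[3,4-bis(benzyloxy)phenyl]pent-4-enoic acid | OC(=O)C[C@@H](c1ccc(OCc2ccccc2)cc1OCC=C)/C=C/c1ccc(OCc2ccccc2)c(OCc2ccccc2)c1 | intermediate
12 | N-acylimidazole of 11 | O=C(C[C@@H](c1ccc(OCc2ccccc2)cc1OCC=C)/C=C/c1ccc(OCc2ccccc2)c(OCc2ccccc2)c1)n1ccnc1 | intermediate (not isolated)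
13 | (R,E)-3-[2-(allyloxy)-4-(benzyloxy)phenyl]-5-[3,4-bis(benzyloxy)phenyl]-N-methoxy-N-methylpent-4-enamide | CON(C)C(=O)C[C@@H](c1ccc(OCc2ccccc2)cc1OCC=C)/C=C/c1ccc(OCc2ccccc2)c(OCc2ccccc2)c1 | intermediate
14 | (R,E)-5-[2-(allyloxy)-4-(benzyloxy)phenyl]-7-[3,4-bis(benzyloxy)phenyl]hepta-1,6-dien-3-one | C=CC(=O)C[C@@H](c1ccc(OCc2ccccc2)cc1OCC=C)/C=C/c1ccc(OCc2ccccc2)c(OCc2ccccc2)c1 | intermediate
15 | 4-(trifluoroacetyl) derivative of 14 (keto–enol mixture, new centre undefined) | C=CC(=O)C(C(=O)C(F)(F)F)[C@@H](c1ccc(OCc2ccccc2)cc1OCC=C)/C=C/c1ccc(OCc2ccccc2)c(OCc2ccccc2)c1 | intermediate (not isolated)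
16 | (R,E)-5-[2-(allyloxy)-4-(benzyloxy)phenyl]-7-[3,4-bis(benzyloxy)phenyl]-4-diazohepta-1,6-dien-3-one | C=CC(=O)C(=[N+]=[N-])[C@@H](c1ccc(OCc2ccccc2)cc1OCC=C)/C=C/c1ccc(OCc2ccccc2)c(OCc2ccccc2)c1 | intermediate (key-step precursor)
17 | acetylene | C#C | starting material
18 | triisopropylsilyl trifluoromethanesulfonate | CC(C)[Si](OS(=O)(=O)C(F)(F)F)(C(C)C)C(C)C | starting material
19 | lithium acetylide | [Li]C#C | intermediate (not isolated)
20 | lithium ethynolate | [Li]OC#C | intermediate (not isolated)
21 | (triisopropylsilyloxy)acetylene | C#CO[Si](C(C)C)(C(C)C)C(C)C | intermediate (key-step precursor)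
22 | vinylketene from 16 (C4 substituent and vinyl group on the ketene α-carbon) | C=CC(=C=O)[C@@H](c1ccc(OCc2ccccc2)cc1OCC=C)/C=C/c1ccc(OCc2ccccc2)c(OCc2ccccc2)c1 | intermediate (not isolated)
23 | 3-(triisopropylsilyloxy)-4-vinylcyclobut-2-enone carrying the C4 substituent at its C4 (ring centre undefined) | O=C1C=C(O[Si](C(C)C)(C(C)C)C(C)C)C1(C=C)[C@@H](c1ccc(OCc2ccccc2)cc1OCC=C)/C=C/c1ccc(OCc2ccccc2)c(OCc2ccccc2)c1 | intermediate (not isolated)
24 | dienylketene from ring opening of 23 | O=C=CC(O[Si](C(C)C)(C(C)C)C(C)C)=C(C=C)[C@@H](c1ccc(OCc2ccccc2)cc1OCC=C)/C=C/c1ccc(OCc2ccccc2)c(OCc2ccccc2)c1 | intermediate (not isolated)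
25 | 3-(triisopropylsilyloxy)cyclohexa-2,4-dienone carrying the C4 substituent at its C4 | O=C1C=C(O[Si](C(C)C)(C(C)C)C(C)C)C(=CC1)[C@@H](c1ccc(OCc2ccccc2)cc1OCC=C)/C=C/c1ccc(OCc2ccccc2)c(OCc2ccccc2)c1 | intermediate (not isolated)
26 | 4-{(1R,2E)-1-[2-(allyloxy)-4-(benzyloxy)phenyl]-3-[3,4-bis(benzyloxy)phenyl]prop-2-en-1-yl}-3-[(triisopropylsilyl)oxy]phenol | Oc1ccc(c(O[Si](C(C)C)(C(C)C)C(C)C)c1)[C@@H](c1ccc(OCc2ccccc2)cc1OCC=C)/C=C/c1ccc(OCc2ccccc2)c(OCc2ccccc2)c1 | intermediate (key-step product)
27 | 3,4-bis(benzyloxy)benzaldehyde | O=Cc1ccc(OCc2ccccc2)c(OCc2ccccc2)c1 | starting material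
28 | rac-1-[3,4-bis(benzyloxy)phenyl]prop-2-yn-1-ol | OC(C#C)c1ccc(OCc2ccccc2)c(OCc2ccccc2)c1 | intermediate
29 | rac-1-[3,4-bis(benzyloxy)phenyl]prop-2-yn-1-yl acetate | CC(=O)OC(C#C)c1ccc(OCc2ccccc2)c(OCc2ccccc2)c1 | intermediate
30 | ether of 26 with the (S)-1-[3,4-bis(benzyloxy)phenyl]prop-2-yn-1-yl group on the phenolic oxygen | C#C[C@H](Oc1ccc(c(O[Si](C(C)C)(C(C)C)C(C)C)c1)[C@@H](c1ccc(OCc2ccccc2)cc1OCC=C)/C=C/c1ccc(OCc2ccccc2)c(OCc2ccccc2)c1)c1ccc(OCc2ccccc2)c(OCc2ccccc2)c1 | intermediate
31 | (2S,3S)-trans-epoxide of the styryl double bond of 30 | C#C[C@H](Oc1ccc(c(O[Si](C(C)C)(C(C)C)C(C)C)c1)[C@@H](c1ccc(OCc2ccccc2)cc1OCC=C)[C@@H]1O[C@H]1c1ccc(OCc2ccccc2)c(OCc2ccccc2)c1)c1ccc(OCc2ccccc2)c(OCc2ccccc2)c1 | intermediate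
32 | phenol from 31 by loss of the allyl group | C#C[C@H](Oc1ccc(c(O[Si](C(C)C)(C(C)C)C(C)C)c1)[C@@H](c1ccc(OCc2ccccc2)cc1O)[C@@H]1O[C@H]1c1ccc(OCc2ccccc2)c(OCc2ccccc2)c1)c1ccc(OCc2ccccc2)c(OCc2ccccc2)c1 | intermediate (not isolated)
33 | (2R,3S,4R)-7-(benzyloxy)-2-[3,4-bis(benzyloxy)phenyl]-4-[4-{[(1S)-1-[3,4-bis(benzyloxy)phenyl]prop-2-yn-1-yl]oxy}-2-[(triisopropylsilyl)oxy]phenyl]chroman-3-ol | c1ccccc1COc1ccc2c(c1)O[C@H](c1ccc(OCc3ccccc3)c(OCc3ccccc3)c1)[C@@H](O)[C@H]2c1ccc(O[C@@H](C#C)c2ccc(OCc3ccccc3)c(OCc3ccccc3)c2)cc1O[Si](C(C)C)(C(C)C)C(C)C | intermediate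
34 | (2R,3S,4R)-7-(benzyloxy)-2-[3,4-bis(benzyloxy)phenyl]-4-{(2S)-2-[3,4-bis(benzyloxy)phenyl]-7-[(triisopropylsilyl)oxy]-2H-chromen-6-yl}chroman-3-ol | c1ccccc1COc1ccc2c(c1)O[C@H](c1ccc(OCc3ccccc3)c(OCc3ccccc3)c1)[C@@H](O)[C@H]2c1cc2c(cc1O[Si](C(C)C)(C(C)C)C(C)C)O[C@H](c1ccc(OCc3ccccc3)c(OCc3ccccc3)c1)C=C2 | intermediate
35 | (2R,3S,4S)-2-[3,4-bis(benzyloxy)phenyl]-6-{(2R,3S,4R)-7-(benzyloxy)-2-[3,4-bis(benzyloxy)phenyl]-3-hydroxychroman-4-yl}-7-[(triisopropylsilyl)oxy]chroman-3,4-diol | c1ccccc1COc1ccc2c(c1)O[C@H](c1ccc(OCc3ccccc3)c(OCc3ccccc3)c1)[C@@H](O)[C@H]2c1cc2c(cc1O[Si](C(C)C)(C(C)C)C(C)C)O[C@H](c1ccc(OCc3ccccc3)c(OCc3ccccc3)c1)[C@@H](O)[C@H]2O | intermediate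
36 | (2R,3S,4S)-2-[3,4-bis(benzyloxy)phenyl]-6-{(2R,3S,4S)-7-(benzyloxy)-2-[3,4-bis(benzyloxy)phenyl]-3-hydroxychroman-4-yl}chroman-3,4,7-triol | c1ccccc1COc1ccc2c(c1)O[C@H](c1ccc(OCc3ccccc3)c(OCc3ccccc3)c1)[C@@H](O)[C@H]2c1cc2c(cc1O)O[C@H](c1ccc(OCc3ccccc3)c(OCc3ccccc3)c1)[C@@H](O)[C@H]2O | intermediate
37 | (2R,3S,4S)-2-(3,4-dihydroxyphenyl)-6-[(2R,3S,4S)-2-(3,4-dihydroxyphenyl)-3,7-dihydroxychroman-4-yl]chroman-3,4,7-triol | Oc1ccc2c(c1)O[C@H](c1ccc(O)c(O)c1)[C@@H](O)[C@H]2c1cc2c(cc1O)O[C@H](c1ccc(O)c(O)c1)[C@@H](O)[C@H]2O | target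

## Step count and least certain steps

Total step count: 21. Longest linear sequence: 17 steps (steps 1, 2, 4 to 10, 12 and 15 to 21).

**Step 12 (key step).** The most likely failure is a 1,2-hydride shift from C4 to the carbene-like carbon in competition with the Wolff shift, which would give a cross-conjugated dienone. Also possible are slow cycloaddition of the hindered, disubstituted ketene (dimerisation, O-acylation of the product phenol) and isomerisation of the styrene if shorter wavelengths reach it. Fallback (the same vinylketene by a thermal route, without diazo compound or light): it sets out from 7. Esterification with but-3-enoic acid (N,N'-dicyclohexylcarbodiimide, 4-(dimethylamino)pyridine) gives the (S)-allylic but-3-enoate F1. Ireland–Claisen rearrangement through the silyl dienol ether (LDA, Me3SiCl) gives the 2-vinyl acid F2, with C4 set as in step 7 and the α-centre irrelevant. 1-Chloro-N,N,2-trimethylpropenylamine gives the acid chloride F3. Et3N in toluene at 60 to 80 °C with 21 present removes HCl to give 22, which passes through 23, 24 and 25 to 26, where the route is rejoined.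

**Step 10.** Enolisation of the simple vinyl ketone may be accompanied by Michael addition or polymerisation, and diazo transfer to the hindered secondary carbon may be slow. Fallback (a vinyl group masked against conjugate addition): it sets out from 13. (E)-2-(Trimethylsilyl)vinyllithium, from (E)-(2-bromovinyl)trimethylsilane and t-BuLi, gives the β-silyl enone F4. The same trifluoroacetylation and diazo transfer give the diazo enone F5. Irradiation with 21 as in step 12 gives the phenol F6, silylated at C4a'. Ipso-protodesilylation (CF3CO2H, CH2Cl2, 0 °C), fast at a carbon ortho and para to oxygen, returns to the route at 26.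

**Step 15.** Ionisation of the electron-rich propargylic acetate without the catalyst would give racemic ether or the methyl ether, and the ligand sense is assumed. Fallback (stoichiometric, stereospecific): it sets out from 28. MnO2 gives the ynone F7. Midland reduction with the Alpine-Borane antipode that gives the R alcohol (alkynyl as the small group) gives F8. A Mitsunobu reaction of F8 with 26 (PPh3, diisopropyl azodicarboxylate, toluene, −20 °C) forms the ether with inversion and returns to the route at 30.

**Step 16.** Poor facial selectivity or low conversion is possible, because the alkene carries the bulky diarylmethyl group and the catalyst may be mismatched with C4. Fallback (substrate control and separation): it sets out from 30. Dimethyldioxirane (acetone, −20 °C) gives 31 together with its (2R,3R)-diastereomer F9. Step 17 on the mixture gives 33 and its 3,4-trans isomer F10. Since C4 is already fixed these are diastereomers and can be separated by chromatography; the route is rejoined at 33.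

**Step 17.** The labile epoxide may be opened by the amine scavenger or by traces of acid before the phenol is free; 5-exo closure may compete with 6-endo; palladium may ionise the propargylic ether. Fallback (order reversed, so that the nucleophile is present when the epoxide forms): it sets out from 30. Pd(PPh3)4 and morpholine give the phenol F11. Shi epoxidation of F11 with the same ketone under bicarbonate buffer (near neutral, phenol protonated) forms 32, which closes as it forms, finished with pyridinium p-toluenesulfonate; the route is rejoined at 33.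

**Step 21.** The benzylic C4'–O bond may be hydrogenolysed alongside the benzyl ethers. Fallback (electron transfer in place of catalytic hydrogenation): it sets out from 36. Lithium 4,4'-di-tert-butylbiphenylide in THF at −78 °C first deprotonates the hydroxyls and then cleaves the aryl benzyl ethers; the C4' alkoxide is a poor leaving group under these conditions. Protonation gives 37 directly. This fallback makes no new compound (F0).

## Further compounds

F1 | step 12 | (S,E)-3-[2-(allyloxy)-4-(benzyloxy)phenyl]-1-[3,4-bis(benzyloxy)phenyl]prop-2-en-1-yl but-3-enoate | C=CCC(=O)O[C@@H](/C=C/c1ccc(OCc2ccccc2)cc1OCC=C)c1ccc(OCc2ccccc2)c(OCc2ccccc2)c1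
F2 | step 12 | (3S,4E)-3-[2-(allyloxy)-4-(benzyloxy)phenyl]-5-[3,4-bis(benzyloxy)phenyl]-2-vinylpent-4-enoic acid (C2 undefined) | OC(=O)C(C=C)[C@@H](c1ccc(OCc2ccccc2)cc1OCC=C)/C=C/c1ccc(OCc2ccccc2)c(OCc2ccccc2)c1
F3 | step 12 | acid chloride of F2 | ClC(=O)C(C=C)[C@@H](c1ccc(OCc2ccccc2)cc1OCC=C)/C=C/c1ccc(OCc2ccccc2)c(OCc2ccccc2)c1
F4 | step 10 | (1E,5R,6E)-5-[2-(allyloxy)-4-(benzyloxy)phenyl]-7-[3,4-bis(benzyloxy)phenyl]-1-(trimethylsilyl)hepta-1,6-dien-3-one | C[Si](C)(C)/C=C/C(=O)C[C@@H](c1ccc(OCc2ccccc2)cc1OCC=C)/C=C/c1ccc(OCc2ccccc2)c(OCc2ccccc2)c1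
F5 | step 10 | 4-diazo derivative of F4 | C[Si](C)(C)/C=C/C(=O)C(=[N+]=[N-])[C@@H](c1ccc(OCc2ccccc2)cc1OCC=C)/C=C/c1ccc(OCc2ccccc2)c(OCc2ccccc2)c1
F6 | step 10 | 2-(trimethylsilyl) derivative of 26 (silyl group ortho to the phenol, at C4a') | Oc1cc(O[Si](C(C)C)(C(C)C)C(C)C)c(cc1[Si](C)(C)C)[C@@H](c1ccc(OCc2ccccc2)cc1OCC=C)/C=C/c1ccc(OCc2ccccc2)c(OCc2ccccc2)c1
F7 | step 15 | 1-[3,4-bis(benzyloxy)phenyl]prop-2-yn-1-one | O=C(C#C)c1ccc(OCc2ccccc2)c(OCc2ccccc2)c1
F8 | step 15 | (R)-1-[3,4-bis(benzyloxy)phenyl]prop-2-yn-1-ol | C#C[C@@H](O)c1ccc(OCc2ccccc2)c(OCc2ccccc2)c1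
F9 | step 16 | (2R,3R)-epoxide, diastereomer of 31 | C#C[C@H](Oc1ccc(c(O[Si](C(C)C)(C(C)C)C(C)C)c1)[C@@H](c1ccc(OCc2ccccc2)cc1OCC=C)[C@H]1O[C@@H]1c1ccc(OCc2ccccc2)c(OCc2ccccc2)c1)c1ccc(OCc2ccccc2)c(OCc2ccccc2)c1
F10 | step 16 | (2S,3R,4R)-isomer of 33 (2,3-trans-3,4-trans) | c1ccccc1COc1ccc2c(c1)O[C@@H](c1ccc(OCc3ccccc3)c(OCc3ccccc3)c1)[C@H](O)[C@H]2c1ccc(O[C@@H](C#C)c2ccc(OCc3ccccc3)c(OCc3ccccc3)c2)cc1O[Si](C(C)C)(C(C)C)C(C)C
F11 | step 17 | phenol from 30 by loss of the allyl group | C#C[C@H](Oc1ccc(c(O[Si](C(C)C)(C(C)C)C(C)C)c1)[C@@H](c1ccc(OCc2ccccc2)cc1O)/C=C/c1ccc(OCc2ccccc2)c(OCc2ccccc2)c1)c1ccc(OCc2ccccc2)c(OCc2ccccc2)c1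
F0 | step 21 | none | none
A1 | alternative 1 | 7-(benzyloxy)-4-[7-(benzyloxy)-2-ethoxy-2H-chromen-6-yl]-2-ethoxy-2H-chromene | c1ccccc1COc1ccc2c(c1)OC(OCC)C=C2c1cc2c(cc1OCc1ccccc1)OC(OCC)C=C2
A2 | alternative 1 | diethyl [3,4-bis(benzyloxy)phenyl]boronate | CCOB(OCC)c1ccc(OCc2ccccc2)c(OCc2ccccc2)c1
A3 | alternative 1 | bis(flav-3-ene) with both C2 aryl groups, (2S,2'S) | c1ccccc1COc1ccc2c(c1)O[C@H](c1ccc(OCc3ccccc3)c(OCc3ccccc3)c1)C=C2c1cc2c(cc1OCc1ccccc1)O[C@H](c1ccc(OCc3ccccc3)c(OCc3ccccc3)c1)C=C2
A4 | alternative 2 | (S)-propargyl ether of the perbenzylated upper flavan-3-ol carrying the ring D phenol | c1ccccc1COc1ccc2c(c1)O[C@H](c1ccc(OCc3ccccc3)c(OCc3ccccc3)c1)[C@@H](OCc1ccccc1)[C@H]2c1ccc(O[C@@H](C#C)c2ccc(OCc3ccccc3)c(OCc3ccccc3)c2)cc1OCc1ccccc1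
A5 | alternative 2 | lower flav-3-ene joined to the protected upper flavan-3-ol | c1ccccc1COc1ccc2c(c1)O[C@H](c1ccc(OCc3ccccc3)c(OCc3ccccc3)c1)[C@@H](OCc1ccccc1)[C@H]2c1cc2c(cc1OCc1ccccc1)O[C@H](c1ccc(OCc3ccccc3)c(OCc3ccccc3)c1)C=C2
A6 | alternative 3 | (R)-2-[3,4-bis(benzyloxy)phenyl]-2-{5-(benzyloxy)-2-[2-(benzyloxy)-4-(triisopropylsilyloxy)benzoyl]phenoxy}acetaldehyde | O=C[C@H](Oc1cc(OCc2ccccc2)ccc1C(=O)c1ccc(O[Si](C(C)C)(C(C)C)C(C)C)cc1OCc1ccccc1)c1ccc(OCc2ccccc2)c(OCc2ccccc2)c1
A7 | alternative 3 | 2,3-trans-4-aryl-flavan-3,4-cis-diol | c1ccccc1COc1ccc2c(c1)O[C@H](c1ccc(OCc3ccccc3)c(OCc3ccccc3)c1)[C@@H](O)[C@]2(O)c1ccc(O[Si](C(C)C)(C(C)C)C(C)C)cc1OCc1ccccc1
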